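I decide to count the D left in each flask, not the E made, and I want one number for it.

    D + Z ⇌ D.Z (K1 = 53 M⁻¹, k1 = 1.5 × 10⁵ M⁻¹ min⁻¹)
    D.Z → Z + E (k2 = 65 min⁻¹)
    Q ⇌ D, rate k3*(cs3 - [D]) while solid is left; crystals form when [D] > cs3 (cs3 = 17 mM, k3 = 3.5 × 10⁻⁴ min⁻¹)
    D + E → X (k4 = 0.095 M⁻¹ min⁻¹)
    Z + E → Z.E (k5 = 0.010 M⁻¹ min⁻¹)

the same everywhere: Z 0.01 mol%; time 20 h

| flask | Q |
|---|---|
| eta | 2.5 mM |
| zeta | 5.0 mM |
| theta | 10 mM |
| epsilon | 20 mM |

- amount of E at the end, in percent of the Q charged for eta, zeta, theta, epsilon, in this order
- how that number moves from the first to the last of them (hardly changes / falls, then rises / falls all the way / rises all the way / rises, then falls)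

- percentages count the Q that a species holds: one X counts as two
- solid, in amounts per volume of the solution: Q
- at the start none of Q is in solution
- "hardly changes" means that all values lie within two and a half points (for a concentration: within two and a half percent of the largest)
- run time (eta): 20 h

D.Z goes forward in a share 2.25% of its partings, and the rest falls back to D + Z. The Michaelis constant 19.3 mM stands above eta's charge, so I treat the loss of D as pseudo-first-order and fold binding rate, forward share, enzyme and time into 1.01, the conversion number of eta, whose meaning is the natural logarithm of how far D falls during the run. Counted as if eta's whole charge stood dissolved from the start, the fraction left is 36.4%. The enzyme is charged in proportion to Q, so the number grows with the charge, up to 8.08 for epsilon, and read by itself it gives a row that rises all the way.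

That number is not enough, though: at the start none of Q is in solution, and the solid has to come in first. Dissolving at its top rate, with no D in solution, brings 7.14 mM into solution during the run, which is 71.4% of theta's charge and 35.7% of epsilon's, less than the >99.9% that the number offers epsilon. My ceilings on E for eta and zeta, from the number, are 63.6% and 86.7%, so with those two the ceilings rise, then fall across the four flasks; they are ceilings and not yields.

The forecast gives 48%, 57%, 44% and 27.5%, a row that rises, then falls, and on epsilon it stands below my ceiling; of the two large charges it says “solid remains, and the run is dissolution-limited”. The flask gives 48.2%, 56.9%, 43.9% and 27.5%, and the row rises, then falls.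

In eta the way back from D.Z to D + Z is the main reason why E falls short of the charge: the run without it ends at 99.1% E against 48.2%, and that way back is what puts the share 2.25% into the number. With the share kept and the clock started at the midpoint of dissolving at top rate, the number leaves 43.5% of eta's charge as D, where 44.0% stands at the end. The same count for zeta leaves 26.9% of its charge, against 31% still there, solid or dissolved, at the end.

The rate constants are assumed; no experiment stands behind them.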